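**Plan**
1. Retrosynthesis: the angelate and the protecting groups come off last; C13=C14 (olefination), C8=C17 (methylenation) and C9–C11 (enolate alkylation) are cut to reach an A/B core, and then C5–C10 and C7–C8 are cut together to an open chain.
2. Enabling feature: in ring B, C6 lies between C5 and C7, so a temporary C6 carbonyl turns C5/C7 into a 1,3-dinucleophile, while C10 and C8 are the β-carbon and the acyl carbon of a β-methyl enoate. Because C5–C10 is the bond shared by rings A and B, one Michael–Claisen sequence closes ring A (C5–C10) and then ring B (C7–C8).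
3. Forward: steps 1–9 build the acyclic keto enoate 13 with C3–O and C18–O tied as an acetonide; step 10 closes both rings; the helper oxygen at C6 is deleted by reductive transposition of a vinylogous ester (steps 11, 12, 14); then the C9 chain, the C8 methylene, the enoate and the angelate are installed.
4. Stereochemistry: C3 from Noyori hydrogenation; C4 from C3 by Frater–Seebach alkylation; C10 and C5 from the acetonide-locked chair in step 10; C9 by equilibration next to the C8 ketone; C13=C14 (E) by olefination; the Z ester from angelic acid.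

Key step: step 10

Remark: labdane numbering is used (decalin C1–C10, chain C11–C16 on C9, C17 on C8, C18 = CH2O on C4, C19 = CH3 on C4, C20 = CH3 on C10); all compounds belong to the enantiomeric series fixed by the SMILES.
Remark: 2-(2-iodoethyl)-2-methyl-1,3-dioxolane (19) and allyl diethylphosphonoacetate (26) are taken as purchasable.

**Step 1**
Reactants: 1 methyl acetoacetate; 2 allyl bromide
Product: 3 methyl 3-oxohept-6-enoate
Conditions: NaH, THF, 0 °C; n-BuLi, 0 °C; then 2, 0 °C → rt; 1 M HCl
Reagents that add atoms: none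
Why: γ-alkylation of the acetoacetate dianion, in which the more basic terminal carbanion reacts selectively with the allylic bromide.

**Step 2**
Reactants: 3 methyl 3-oxohept-6-enoate
Product: 4 methyl (3R)-3-hydroxyhept-6-enoate
Conditions: H2 (4 atm), RuCl2[(R)-BINAP] (cat.), MeOH, 50 °C
Reagents that add atoms: none
Why: Noyori asymmetric hydrogenation of a β-keto ester, in which the (R)-BINAP ruthenium catalyst reduces one face of the chelated ketone to set C3 as R, while the low pressure should spare the isolated terminal alkene.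

**Step 3**
Reactants: 4 methyl (3R)-3-hydroxyhept-6-enoate
Product: 5 methyl (2R,3R)-3-hydroxy-2-methylhept-6-enoate
Conditions: LiN(i-Pr)2 (2.2 equiv), THF, −78 → −20 °C; MeI, DMPU, −78 → 0 °C; 1 M HCl
Reagents that add atoms: iodomethane, CI
Why: Frater–Seebach alkylation, in which the chelated dianion is methylated on the face anti to the C3 substituent to give the anti product; this methyl becomes C19.

**Step 4**
Reactants: 5 methyl (2R,3R)-3-hydroxy-2-methylhept-6-enoate; 6 methallyl bromide (3-bromo-2-methylprop-1-ene)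
Product: 7 methyl (2R,3R)-3-hydroxy-2-methyl-2-(2-methylprop-2-en-1-yl)hept-6-enoate
Conditions: LiN(i-Pr)2 (2.5 equiv), THF, −78 → −20 °C; then 6, DMPU, −78 → 0 °C; 1 M HCl
Reagents that add atoms: none
Why: second Frater–Seebach alkylation of the now α-methylated dianion, again anti to the C3 oxygen, which should create the quaternary C4 with the configuration of the target; the methallyl group carries C5–C7 with C6 masked as an alkene.

**Step 5**
Reactants: 7 methyl (2R,3R)-3-hydroxy-2-methyl-2-(2-methylprop-2-en-1-yl)hept-6-enoate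
Product: 8 (2S,3R)-2-methyl-2-(2-methylprop-2-en-1-yl)hept-6-ene-1,3-diol
Conditions: LiAlH4, THF, 0 °C → rt; 1 M HCl
Reagents that add atoms: none
Why: hydride reduction of the hindered ester to the primary alcohol (the future C18–OH) without touching a stereocentre.

**Step 6**
Reactants: 8 (2S,3R)-2-methyl-2-(2-methylprop-2-en-1-yl)hept-6-ene-1,3-diol
Product: 9 (4R,5S)-4-(but-3-en-1-yl)-2,2,5-trimethyl-5-(2-methylprop-2-en-1-yl)-1,3-dioxane
Conditions: 2,2-dimethoxypropane, PPTS (cat.), CH2Cl2, rt
Reagents that add atoms: 2,2-dimethoxypropane, COC(C)(C)OC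
Why: acetonide formation from the 1,3-diol, giving a chair 1,3-dioxane that protects both oxygens and places the two carbon arms equatorial for the later ring closure.

**Step 7**
Reactants: 9 (4R,5S)-4-(but-3-en-1-yl)-2,2,5-trimethyl-5-(2-methylprop-2-en-1-yl)-1,3-dioxane
Product: 10 4-[(4R,5S)-2,2,5-trimethyl-5-(2-methylprop-2-en-1-yl)-1,3-dioxan-4-yl]butan-2-one
Conditions: PdCl2 (cat.), CuCl, O2 (1 atm), DMF/H2O, rt
Reagents that add atoms: water, O (supplies the carbonyl oxygen; O2 is the terminal oxidant)
Why: Tsuji–Wacker oxidation, which converts only the monosubstituted alkene into the methyl ketone (C10=O with C20) and leaves the 1,1-disubstituted alkene untouched.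

**Step 8**
Reactants: 10 4-[(4R,5S)-2,2,5-trimethyl-5-(2-methylprop-2-en-1-yl)-1,3-dioxan-4-yl]butan-2-one; 11 trimethyl phosphonoacetate
Product: 12 methyl (2E)-3-methyl-5-[(4R,5S)-2,2,5-trimethyl-5-(2-methylprop-2-en-1-yl)-1,3-dioxan-4-yl]pent-2-enoate
Conditions: NaH, 11, THF, 0 °C; then 10, 0 → 60 °C
Reagents that add atoms: none
Why: Horner–Wadsworth–Emmons olefination of the methyl ketone installs C9 and C8 as a β-methyl enoate; the E isomer should predominate and the minor Z isomer is carried along, since step 10 runs under equilibrating conditions.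

**Step 9**
Reactants: 12 methyl (2E)-3-methyl-5-[(4R,5S)-2,2,5-trimethyl-5-(2-methylprop-2-en-1-yl)-1,3-dioxan-4-yl]pent-2-enoate
Product: 13 methyl (2E)-3-methyl-5-[(4R,5S)-2,2,5-trimethyl-5-(2-oxopropyl)-1,3-dioxan-4-yl]pent-2-enoate
Conditions: O3 (1 equiv, to consumption of 12), CH2Cl2, −78 °C; then Me2S, −78 °C → rt
Reagents that add atoms: ozone, [O-][O+]=O
Why: ozonolysis, in which the electron-rich 1,1-disubstituted alkene reacts much faster than the conjugated enoate, unmasks the C6 methyl ketone.

**Step 10**
Reactants: 13 methyl (2E)-3-methyl-5-[(4R,5S)-2,2,5-trimethyl-5-(2-oxopropyl)-1,3-dioxan-4-yl]pent-2-enoate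
Product: 15 3,18-O-isopropylidene-3,18-dihydroxy-11,12,13,14,15,16,17-heptanorlabdane-6,8-dione (trans-fused), via Michael adduct keto ester 14 (not isolated)
Conditions: KOt-Bu (3 equiv), THF (0.01 M), 0 → 60 °C; then 1 M HCl to pH 4, 0 °C
Reagents that add atoms: none
Why: KOt-Bu equilibrates the ketone enolates; the C5 enolate adds to C10 of the β-methyl enoate (Michael addition) and, after proton transfer, the C7 enolate of the same ketone acylates the C8 ester (Claisen condensation), the final deprotonation of the 1,3-dione making the sequence irreversible. The closest known reaction type is the consecutive Michael–Claisen annulation of a ketone with an α,β-unsaturated ester to a cyclohexane-1,3-dione (as in dimedone-type syntheses), run here within one chain so that two rings form. Ring A closes by 6-exo-trig conjugate addition (C5–C10) and ring B by 6-exo-trig acyl substitution at C8 (C7–C8). C10 is controlled by the trans-fused acetonide, which locks the nascent ring A in one chair with both reacting arms equatorial and the C4 methyl axial, so that C5 should attack the enoate face that leaves the small C20 methyl axial and the CH2CO2Me arm equatorial; C5 is controlled by the equatorial preference of its acetyl arm and stays epimerisable (α to C6=O) until the Claisen step, which only the diequatorial adduct can undergo to a trans-decalin. The step needs regioselectivity between the C5 and C7 enolates, secured by ring size (the C7 enolate would have to close an eight-membered ring), and convergence of the E/Z enoates, secured by the reversibility of the Michael addition. High dilution suppresses intermolecular condensation.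

**Step 11**
Reactants: 15 3,18-O-isopropylidene-3,18-dihydroxy-11,12,13,14,15,16,17-heptanorlabdane-6,8-dione
Product: 16 3,18-O-isopropylidene-3,18-dihydroxy-8-methoxy-11,12,13,14,15,16,17-heptanorlabd-7-en-6-one
Conditions: K2CO3, Me2SO4, acetone, reflux
Reagents that add atoms: dimethyl sulfate, COS(=O)(=O)OC
Why: O-alkylation of the dione enolate by a hard electrophile; the C8 oxygen, flanked by two CH2 groups, is far more accessible than the C6 oxygen next to the C5 methine and the C4 substituents, so the 8-methoxy enone should predominate.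

**Step 12**
Reactants: 16 3,18-O-isopropylidene-3,18-dihydroxy-8-methoxy-11,12,13,14,15,16,17-heptanorlabd-7-en-6-one
Product: 18 3,18-O-isopropylidene-3,18-dihydroxy-11,12,13,14,15,16,17-heptanorlabd-6-en-8-one, via allylic alcohol 17 (not isolated)
Conditions: LiAlH4, Et2O, 0 °C; then 1 M HCl, THF, 0 °C (short contact)
Reagents that add atoms: water, O
Why: Stork–Danheiser reductive transposition, in which 1,2-hydride addition at C6 followed by acid hydrolysis of the enol ether with loss of the C6 hydroxyl gives the C8 enone, so the helper oxygen at C6 is removed while C8 keeps its carbonyl.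

**Step 13**
Reactants: 18 3,18-O-isopropylidene-3,18-dihydroxy-11,12,13,14,15,16,17-heptanorlabd-6-en-8-one; 19 2-(2-iodoethyl)-2-methyl-1,3-dioxolane
Product: 20 13,13-ethylenedioxy-3,18-O-isopropylidene-3,18-dihydroxy-14,15,17-trinorlabd-6-en-8-one (C9 epimer, chain trans to C20)
Conditions: LiN(i-Pr)2, THF, −78 °C; then 19, DMPU, −78 → −20 °C
Reagents that add atoms: none
Why: kinetic α′-deprotonation of the enone can occur only at C9, and SN2 alkylation of this cross-conjugated enolate attaches C11–C13 and C16 with C13 masked as a dioxolane; attack anti to the axial C20 methyl is expected, and the C9 configuration is corrected in step 14.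

**Step 14**
Reactants: 20 13,13-ethylenedioxy-3,18-O-isopropylidene-3,18-dihydroxy-14,15,17-trinorlabd-6-en-8-one (C9 epimer)
Product: 22 13,13-ethylenedioxy-3,18-O-isopropylidene-3,18-dihydroxy-14,15,17-trinorlabdan-8-one, via C9-epimeric saturated ketone 21 (not isolated)
Conditions: H2 (1 atm), Pd/C, EtOAc, rt; filter; NaOMe (cat.), MeOH, rt
Reagents that add atoms: none
Why: heterogeneous hydrogenation of the disubstituted enone alkene, then base equilibration through the C8 enolate, which should place the C9 chain equatorial (9-H axial, trans to C20) as in the target.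

**Step 15**
Reactants: 22 13,13-ethylenedioxy-3,18-O-isopropylidene-3,18-dihydroxy-14,15,17-trinorlabdan-8-one
Product: 23 13,13-ethylenedioxy-3,18-O-isopropylidene-14,15-dinorlabd-8(17)-ene-3,18-diol
Conditions: Ph3PCH3Br, KOt-Bu, toluene, 80 °C
Reagents that add atoms: methyltriphenylphosphonium bromide, C[P+](c1ccccc1)(c1ccccc1)c1ccccc1.[Br-]
Why: Wittig methylenation of the hindered C8 ketone gives the exocyclic C8=C17 alkene, the only other carbonyl (C13) being masked.

**Step 16**
Reactants: 23 13,13-ethylenedioxy-3,18-O-isopropylidene-14,15-dinorlabd-8(17)-ene-3,18-diol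
Product: 24 3,18-dihydroxy-14,15-dinorlabd-8(17)-en-13-one
Conditions: 1 M HCl, THF, rt
Reagents that add atoms: water, O
Why: aqueous acid hydrolyses both the dioxolane and the acetonide; dilute acid at room temperature should not isomerise the 1,1-disubstituted alkene.

**Step 17**
Reactants: 24 3,18-dihydroxy-14,15-dinorlabd-8(17)-en-13-one
Product: 25 18-(tert-butyldimethylsilyloxy)-3-hydroxy-14,15-dinorlabd-8(17)-en-13-one
Conditions: TBSCl, imidazole, CH2Cl2, 0 °C
Reagents that add atoms: tert-butyldimethylsilyl chloride, CC(C)(C)[Si](C)(C)Cl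
Why: silylation of the primary alcohol should be much faster than that of the hindered secondary C3–OH, which is left free for the later acylation.

**Step 18**
Reactants: 25 18-(tert-butyldimethylsilyloxy)-3-hydroxy-14,15-dinorlabd-8(17)-en-13-one; 26 allyl diethylphosphonoacetate
Product: 27 allyl (13E)-18-(tert-butyldimethylsilyloxy)-3-hydroxylabda-8(17),13-dien-15-oate
Conditions: NaH, 26, THF, 0 °C; then 25, rt → 50 °C
Reagents that add atoms: none
Why: Horner–Wadsworth–Emmons olefination of the methyl ketone with the preformed sodium phosphonate builds C13=C14 with the E isomer favoured (chain trans to the ester); the phosphonate anion is too weak a base to deprotonate C3–OH, and the minor Z isomer is removed by chromatography.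

**Step 19**
Reactants: 27 allyl (13E)-18-(tert-butyldimethylsilyloxy)-3-hydroxylabda-8(17),13-dien-15-oate; 28 angelic acid
Product: 30 allyl (13E)-3-angeloyloxy-18-(tert-butyldimethylsilyloxy)labda-8(17),13-dien-15-oate, via angelic 2,4,6-trichlorobenzoic mixed anhydride 29 (not isolated)
Conditions: 28, 2,4,6-trichlorobenzoyl chloride, Et3N, toluene, rt; then 27, 80 °C
Reagents that add atoms: none
Why: Yamaguchi esterification through the mixed anhydride, run without a nucleophilic catalyst, should acylate the hindered equatorial C3–OH while keeping the Z geometry of the angelate.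

**Step 20**
Reactants: 30 allyl (13E)-3-angeloyloxy-18-(tert-butyldimethylsilyloxy)labda-8(17),13-dien-15-oate
Product: 31 (13E)-3-angeloyloxy-18-(tert-butyldimethylsilyloxy)labda-8(17),13-dien-15-oic acid
Conditions: Pd(PPh3)4 (cat.), morpholine, THF, rt
Reagents that add atoms: none
Why: zerovalent palladium ionises the allyl ester to a π-allyl complex that morpholine traps, which frees the C15 acid while the angelate and the silyl ether stay intact.

**Step 21**
Reactants: 31 (13E)-3-angeloyloxy-18-(tert-butyldimethylsilyloxy)labda-8(17),13-dien-15-oic acid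
Product: 32 (3R,4S,5S,9R,10S,13E)-3-[(Z)-2-methylbut-2-enoyloxy]-18-hydroxylabda-8(17),13-dien-15-oic acid (target)
Conditions: HF·pyridine, pyridine, THF, 0 °C → rt
Reagents that add atoms: none
Why: fluoride cleaves the primary silyl ether under buffered, weakly acidic conditions that should avoid 1,3-acyl migration of the angelate and isomerisation of the exocyclic alkene.

**Compound list**
1 | methyl acetoacetate | CC(=O)CC(=O)OC | starting material
2 | allyl bromide | C=CCBr | starting material
3 | methyl 3-oxohept-6-enoate | C=CCCC(=O)CC(=O)OC | intermediate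
4 | methyl (3R)-3-hydroxyhept-6-enoate | C=CCC[C@@H](O)CC(=O)OC | intermediate
5 | methyl (2R,3R)-3-hydroxy-2-methylhept-6-enoate | C=CCC[C@@H](O)[C@@H](C)C(=O)OC | intermediate
6 | methallyl bromide (3-bromo-2-methylprop-1-ene) | C=C(C)CBr | starting material
7 | methyl (2R,3R)-3-hydroxy-2-methyl-2-(2-methylprop-2-en-1-yl)hept-6-enoate | C=CCC[C@@H](O)[C@](CC(C)=C)(C)C(=O)OC | intermediate
8 | (2S,3R)-2-methyl-2-(2-methylprop-2-en-1-yl)hept-6-ene-1,3-diol | C=CCC[C@@H](O)[C@](CC(C)=C)(C)CO | intermediate
9 | (4R,5S)-4-(but-3-en-1-yl)-2,2,5-trimethyl-5-(2-methylprop-2-en-1-yl)-1,3-dioxane | C=CCC[C@H]1OC(C)(C)OC[C@@]1(CC(C)=C)C | intermediate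
10 | 4-[(4R,5S)-2,2,5-trimethyl-5-(2-methylprop-2-en-1-yl)-1,3-dioxan-4-yl]butan-2-one | CC(=O)CC[C@H]1OC(C)(C)OC[C@@]1(CC(C)=C)C | intermediate
11 | trimethyl phosphonoacetate | COC(=O)CP(=O)(OC)OC | starting material
12 | methyl (2E)-3-methyl-5-[(4R,5S)-2,2,5-trimethyl-5-(2-methylprop-2-en-1-yl)-1,3-dioxan-4-yl]pent-2-enoate (minor 2Z isomer carried along) | COC(=O)/C=C(\C)CC[C@H]1OC(C)(C)OC[C@@]1(CC(C)=C)C | intermediate
13 | methyl (2E)-3-methyl-5-[(4R,5S)-2,2,5-trimethyl-5-(2-oxopropyl)-1,3-dioxan-4-yl]pent-2-enoate | COC(=O)/C=C(\C)CC[C@H]1OC(C)(C)OC[C@@]1(CC(C)=O)C | intermediate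
14 | Michael adduct formed in the flask in step 10: ring A closed, acetyl on C5 and CH2CO2Me on C10, acetonide retained | CC(=O)[C@H]2[C@@](C)(CC[C@@H](OC(C)(C)OC3)[C@@]23C)CC(=O)OC | intermediate
15 | 3,18-O-isopropylidene-3,18-dihydroxy-11,12,13,14,15,16,17-heptanorlabdane-6,8-dione (trans-fused; C3, C4, C5, C10 as in 32) | O=C1CC(=O)[C@H]2[C@@](C)(CC[C@@H](OC(C)(C)OC3)[C@@]23C)C1 | intermediate
16 | 3,18-O-isopropylidene-3,18-dihydroxy-8-methoxy-11,12,13,14,15,16,17-heptanorlabd-7-en-6-one | COC1=CC(=O)[C@H]2[C@@](C)(CC[C@@H](OC(C)(C)OC3)[C@@]23C)C1 | intermediate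
17 | 3,18-O-isopropylidene-8-methoxy-11,12,13,14,15,16,17-heptanorlabd-7-ene-3,6,18-triol (C6 epimers; formed in the flask in step 12) | COC1=CC(O)[C@H]2[C@@](C)(CC[C@@H](OC(C)(C)OC3)[C@@]23C)C1 | intermediate
18 | 3,18-O-isopropylidene-3,18-dihydroxy-11,12,13,14,15,16,17-heptanorlabd-6-en-8-one | O=C1C=C[C@H]2[C@@](C)(CC[C@@H](OC(C)(C)OC3)[C@@]23C)C1 | intermediate
19 | 2-(2-iodoethyl)-2-methyl-1,3-dioxolane | CC1(CCI)OCCO1 | starting material
20 | 13,13-ethylenedioxy-3,18-O-isopropylidene-3,18-dihydroxy-14,15,17-trinorlabd-6-en-8-one, C9 epimer (chain trans to C20) | O=C1C=C[C@H]2[C@@](C)(CC[C@@H](OC(C)(C)OC3)[C@@]23C)[C@H]1CCC4(C)OCCO4 | intermediate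
21 | 13,13-ethylenedioxy-3,18-O-isopropylidene-3,18-dihydroxy-14,15,17-trinorlabdan-8-one, C9 epimer (formed in the flask in step 14) | O=C1CC[C@H]2[C@@](C)(CC[C@@H](OC(C)(C)OC3)[C@@]23C)[C@H]1CCC4(C)OCCO4 | intermediate
22 | 13,13-ethylenedioxy-3,18-O-isopropylidene-3,18-dihydroxy-14,15,17-trinorlabdan-8-one (C9 as in 32) | O=C1CC[C@H]2[C@@](C)(CC[C@@H](OC(C)(C)OC3)[C@@]23C)[C@@H]1CCC4(C)OCCO4 | intermediate
23 | 13,13-ethylenedioxy-3,18-O-isopropylidene-14,15-dinorlabd-8(17)-ene-3,18-diol | C=C1CC[C@H]2[C@@](C)(CC[C@@H](OC(C)(C)OC3)[C@@]23C)[C@@H]1CCC4(C)OCCO4 | intermediate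
24 | 3,18-dihydroxy-14,15-dinorlabd-8(17)-en-13-one | C=C1CC[C@H]2[C@@](C)(CC[C@@H](O)[C@]2(C)CO)[C@@H]1CCC(C)=O | intermediate
25 | 18-(tert-butyldimethylsilyloxy)-3-hydroxy-14,15-dinorlabd-8(17)-en-13-one | C=C1CC[C@H]2[C@@](C)(CC[C@@H](O)[C@]2(C)CO[Si](C)(C)C(C)(C)C)[C@@H]1CCC(C)=O | intermediate
26 | allyl diethylphosphonoacetate | C=CCOC(=O)CP(=O)(OCC)OCC | starting material
27 | allyl (13E)-18-(tert-butyldimethylsilyloxy)-3-hydroxylabda-8(17),13-dien-15-oate | C=C1CC[C@H]2[C@@](C)(CC[C@@H](O)[C@]2(C)CO[Si](C)(C)C(C)(C)C)[C@@H]1CC/C(C)=C/C(=O)OCC=C | intermediate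
28 | angelic acid ((Z)-2-methylbut-2-enoic acid) | C/C=C(/C)C(=O)O | starting material
29 | (Z)-2-methylbut-2-enoic 2,4,6-trichlorobenzoic anhydride (formed in the flask in step 19) | C/C=C(/C)C(=O)OC(=O)c1c(Cl)cc(Cl)cc1Cl | intermediate
30 | allyl (13E)-3-angeloyloxy-18-(tert-butyldimethylsilyloxy)labda-8(17),13-dien-15-oate | C=C1CC[C@H]2[C@@](C)(CC[C@@H](OC(=O)/C(C)=C\C)[C@]2(C)CO[Si](C)(C)C(C)(C)C)[C@@H]1CC/C(C)=C/C(=O)OCC=C | intermediate
31 | (13E)-3-angeloyloxy-18-(tert-butyldimethylsilyloxy)labda-8(17),13-dien-15-oic acid | C=C1CC[C@H]2[C@@](C)(CC[C@@H](OC(=O)/C(C)=C\C)[C@]2(C)CO[Si](C)(C)C(C)(C)C)[C@@H]1CC/C(C)=C/C(=O)O | intermediate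
32 | (3R,4S,5S,9R,10S,13E)-3-[(Z)-2-methylbut-2-enoyloxy]-18-hydroxylabda-8(17),13-dien-15-oic acid | C=C1CC[C@H]2[C@@](C)(CC[C@@H](OC(=O)/C(C)=C\C)[C@]2(C)CO)[C@@H]1CC/C(C)=C/C(=O)O | target

**Totals and risks**
Total step count: 21. Longest linear sequence: 21 steps (1 → 32); all other building blocks are purchased.

The three steps most likely to fail:

Step 10. The conjugate addition onto the fully β-substituted, singly activated enoate may be slow compared with γ-deprotonation of the enoate and retro-Michael reversion, and the facial selectivity at C10 may be incomplete. Fallback: set out from ketone 10 and use a doubly activated acceptor with a traceless ester. Knoevenagel condensation of 10 with dimethyl malonate (TiCl4, pyridine, THF, 0 °C → rt) would give the alkylidene malonate dimethyl 2-{4-[(4R,5S)-2,2,5-trimethyl-5-(2-methylprop-2-en-1-yl)-1,3-dioxan-4-yl]butan-2-ylidene}propanedioate F1. Ozonolysis as in step 9 would give the keto alkylidene malonate F2. NaOMe in MeOH at reflux should then effect a fast, reversible Michael addition, in which the bulky malonyl arm strongly prefers the equatorial position, followed by Claisen closure to the 9-methoxycarbonyl dione F3. Krapcho dealkoxycarbonylation (LiCl, wet DMSO, 130 °C) comes back to the route at 15.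

Step 11. Methylation of the ambident dione enolate may occur at the C6 oxygen or at C7 instead of the C8 oxygen, which after step 12 would delete the wrong carbonyl. Fallback: set out from 15 and let a carbonyl condensation decide the regiochemistry. Pyrrolidine (toluene, reflux, removal of water) should add to the less hindered C8 carbonyl carbon and give the 8-(pyrrolidin-1-yl) enaminone F4. LiAlH4 reduction of the C6 carbonyl would give the amino allylic alcohol F5, whose mild aqueous acid hydrolysis comes back to the route at 18.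

Step 13. SN2 alkylation of the hindered C9 enolate with an unactivated primary iodide may be slow, which allows proton transfer between enolate and product, enolate equilibration and polyalkylation. Fallback: set out from 18 and alkylate a metalated hydrazone instead of the lithium enolate. Condensation with N,N-dimethylhydrazine (cat. AcOH, EtOH, reflux) would give the N,N-dimethylhydrazone F6. Deprotonation at C9 with LiN(i-Pr)2 and alkylation of the more nucleophilic aza-enolate with 19 would give the alkylated hydrazone F7. Neutral hydrolysis (CuCl2, THF/H2O, pH 7) comes back to the route at 20.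

**Further compounds**
F1 | step 10 | dimethyl 2-{4-[(4R,5S)-2,2,5-trimethyl-5-(2-methylprop-2-en-1-yl)-1,3-dioxan-4-yl]butan-2-ylidene}propanedioate | COC(=O)C(C(=O)OC)=C(C)CC[C@H]1OC(C)(C)OC[C@@]1(CC(C)=C)C
F2 | step 10 | dimethyl 2-{4-[(4R,5S)-2,2,5-trimethyl-5-(2-oxopropyl)-1,3-dioxan-4-yl]butan-2-ylidene}propanedioate | COC(=O)C(C(=O)OC)=C(C)CC[C@H]1OC(C)(C)OC[C@@]1(CC(C)=O)C
F3 | step 10 | 9-methoxycarbonyl derivative of dione 15 (methyl ester on C9, C9 epimers) | O=C1CC(=O)[C@H]2[C@@](C)(CC[C@@H](OC(C)(C)OC3)[C@@]23C)C1C(=O)OC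
F4 | step 11 | 3,18-O-isopropylidene-3,18-dihydroxy-8-(pyrrolidin-1-yl)-11,12,13,14,15,16,17-heptanorlabd-7-en-6-one | C1CCN(C1)C4=CC(=O)[C@H]2[C@@](C)(CC[C@@H](OC(C)(C)OC3)[C@@]23C)C4
F5 | step 11 | 3,18-O-isopropylidene-8-(pyrrolidin-1-yl)-11,12,13,14,15,16,17-heptanorlabd-7-ene-3,6,18-triol (C6 epimers) | C1CCN(C1)C4=CC(O)[C@H]2[C@@](C)(CC[C@@H](OC(C)(C)OC3)[C@@]23C)C4
F6 | step 13 | N,N-dimethylhydrazone of enone 18 | CN(C)N=C1C=C[C@H]2[C@@](C)(CC[C@@H](OC(C)(C)OC3)[C@@]23C)C1
F7 | step 13 | N,N-dimethylhydrazone of alkylated enone 20 | CN(C)N=C1C=C[C@H]2[C@@](C)(CC[C@@H](OC(C)(C)OC3)[C@@]23C)[C@H]1CCC4(C)OCCO4
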